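Ring A (the acylated cyclohexanetrione; C1 the ring ketone, C2 hexanoyl-bearing, C4 quaternary, C6 bridge-bearing) is a cyclised tetraketide. Its hexanoyl oxygen is 1,3 to O3, and the ring-B phenol oxygen ortho to the CH2 bridge can reach C1 through a six-membered lactone. Cutting C1–C2 and C5–C6 therefore turns ring A into two lactones: a (3S)-3-methyl-3-prenyl-6-pentylpyran-2,4-dione (its ring oxygen becomes the hexanoyl C=O) and an 8-butanoylchroman-2-one (its ring oxygen becomes the phenol). One Claisen–Dieckmann cascade between the chromanone enolate and the pyrandione forms both bonds, uses every atom of both partners and gives the unprotected target. The stereocentre is set earlier by palladium-catalysed asymmetric prenylation.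

Key step: step 7

Assumption: compounds are drawn as single tautomers and descriptors refer to these; the sense of induction of the Trost ligand in step 3 cannot be predicted with confidence, so the (R,R)-ligand is written and its mirror image is used if analysis of the pyrandione shows the opposite sense.

Step 1
Reactants: 1 ethyl 2-methyl-3-oxobutanoate; 2 ethyl hexanoate
Product: 3 ethyl 2-methyl-3,5-dioxodecanoate
Conditions: 1 (2 equiv), NaH, THF, 0 °C; n-BuLi, 0 °C; then 2 (1 equiv), 0 °C → rt; aq. HCl
Reagents that add atoms: none
Why: γ-Acylation of a β-keto ester dianion with an ester (Huckin–Weiler dianion chemistry, a Claisen condensation at the terminal methyl) gives the 3,5-dioxo ester, the second equivalent of dianion taking up the acidic proton of the product.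

Step 2
Reactants: 3 ethyl 2-methyl-3,5-dioxodecanoate
Product: 4 4-hydroxy-3-methyl-6-pentyl-2H-pyran-2-one
Conditions: DBU, toluene, reflux; aq. HCl
Reagents that add atoms: none
Why: Base-mediated enol-lactonisation of a 3,5-dioxo ester (O-acylation by the C5 enol with loss of ethanol) is the standard route to 4-hydroxy-2-pyranones.

Step 3
Reactants: 4 4-hydroxy-3-methyl-6-pentyl-2H-pyran-2-one; 5 3-methylbut-2-en-1-yl acetate (prenyl acetate)
Product: 6 (3S)-3-methyl-3-(3-methylbut-2-en-1-yl)-6-pentyl-2H-pyran-2,4(3H)-dione
Conditions: Pd2(dba)3·CHCl3 (cat.), (R,R)-DACH-phenyl Trost ligand [N,N'-((1R,2R)-cyclohexane-1,2-diyl)bis(2-(diphenylphosphanyl)benzamide)] (cat.), Et3N, CH2Cl2 (dry), 0 °C → rt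
Reagents that add atoms: none
Why: Tsuji–Trost asymmetric allylic alkylation: the soft pyranone anion attacks the unsubstituted terminus of the π-prenyl palladium complex at C3 (any O-prenyl ether re-ionises under zerovalent palladium and funnels to the irreversible C–C product), and the chiral pocket of the ligand should differentiate the enantiotopic faces of the planar enolate, whose lactone and vinylogous-ester flanks differ, to set the quaternary (S)-centre.

Step 4
Reactants: 7 benzene-1,3,5-triol (phloroglucinol); 8 butanoyl chloride
Product: 9 1-(2,4,6-trihydroxyphenyl)butan-1-one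
Conditions: AlCl3, PhNO2/CH2Cl2, 0 °C → 40 °C; aq. HCl
Reagents that add atoms: none
Why: Friedel–Crafts acylation of the symmetric triol should stop after one acyl group because the chelated aryl ketone deactivates the ring.

Step 5
Reactants: 9 1-(2,4,6-trihydroxyphenyl)butan-1-one
Product: 10 1-(2,6-dihydroxy-4-methoxyphenyl)butan-1-one
Conditions: Me2SO4 (1 equiv), K2CO3 (1 equiv), acetone, rt → reflux
Reagents that add atoms: dimethyl sulfate, COS(=O)(=O)OC
Why: Williamson methylation with one equivalent of reagent should select the 4-OH, the only phenol not hydrogen-bonded to the ketone and therefore the most acidic and nucleophilic one.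

Step 6
Reactants: 10 1-(2,6-dihydroxy-4-methoxyphenyl)butan-1-one; 11 acrylic acid
Product: 12 8-butanoyl-7-hydroxy-5-methoxy-3,4-dihydro-2H-chromen-2-one
Conditions: 11 (1.2 equiv), Amberlyst-15, toluene, reflux (Dean–Stark)
Reagents that add atoms: none
Why: Acid-catalysed Friedel–Crafts conjugate addition (hydroarylation) of the electron-rich ring to acrylic acid followed by lactonisation with the adjacent phenol; the two free ring positions of 10 are equivalent by symmetry, so only one regioisomer can form, and the new lactone deactivates the ring towards a second annulation.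

Step 7
Reactants: 12 8-butanoyl-7-hydroxy-5-methoxy-3,4-dihydro-2H-chromen-2-one; 6 (3S)-3-methyl-3-(3-methylbut-2-en-1-yl)-6-pentyl-2H-pyran-2,4(3H)-dione
Product: 15 (4R)-6-[(3-butanoyl-2,4-dihydroxy-6-methoxyphenyl)methyl]-2-hexanoyl-3,5-dihydroxy-4-methyl-4-(3-methylbut-2-en-1-yl)cyclohexa-2,5-dien-1-one (target), via dilithium phenoxide-enolate 13 (not isolated), via ring-opened Claisen adduct 14 (not isolated)
Conditions: LiN(SiMe3)2 (2.05 equiv), THF, −78 °C, 12 added to the base; then 6 (1 equiv), −78 °C → rt; cold 0.5 M HCl
Reagents that add atoms: none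
Why: Two equivalents of base convert 12 into dianion 13: the first turns the 7-OH/8-butanoyl pair into a chelated o-acylphenoxide (a vinylogous carboxylate with deactivated α-hydrogens), and the second enolises the more acidic aryl-lactone α-CH2. The enolate carbon adds to the lactone carbonyl of 6, a vinylogous anhydride and the only acyl carbon of 6 with a leaving group; the ring oxygen leaves as the 1,3-diketone enolate of 14 (first new bond, C5–C6 of ring A), and the central carbon of that enolate is then acylated by the aryl lactone with release of the ring-B phenoxide (second new bond, C1–C2). The closest known reaction types are the crossed Claisen acylation of an ester enolate by an enol ester and the Claisen (Dieckmann-type) cyclisation of 3,5,7-trioxoalkanoates to 2-acylcyclohexane-1,3,5-triones; ring A closes in a 6-(enolendo)-exo-trig mode. No stereocentre is created: the quaternary centre of 6 cannot enolise and is carried through unchanged (its descriptor changes from S to R only because the CIP ranks of its two carbonyl neighbours swap), and the transient C3 centre of 14 ends as an sp2 carbon. The step needs site-selective enolisation (secured by the phenoxide and the lactone acidity, with exactly two equivalents of base), attack at the lactone and not at the vinylogous-ester carbons of 6 (secured by the leaving group), and C- over O-acylation with the right regiochemistry (secured because only one carbon of 14 lies between two ketones and the trione anion is the thermodynamic sink).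

Compound list
1 | ethyl 2-methyl-3-oxobutanoate | CCOC(=O)C(C)C(C)=O | starting material
2 | ethyl hexanoate | CCCCCC(=O)OCC | starting material
3 | ethyl 2-methyl-3,5-dioxodecanoate | CCCCCC(=O)CC(=O)C(C)C(=O)OCC | intermediate
4 | 4-hydroxy-3-methyl-6-pentyl-2H-pyran-2-one | CCCCCc1cc(O)c(C)c(=O)o1 | intermediate
5 | 3-methylbut-2-en-1-yl acetate (prenyl acetate) | CC(=O)OCC=C(C)C | starting material
6 | (3S)-3-methyl-3-(3-methylbut-2-en-1-yl)-6-pentyl-2H-pyran-2,4(3H)-dione | CCCCCC1=CC(=O)[C@](C)(CC=C(C)C)C(=O)O1 | intermediate
7 | benzene-1,3,5-triol (phloroglucinol) | Oc1cc(O)cc(O)c1 | starting material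
8 | butanoyl chloride | CCCC(=O)Cl | starting material
9 | 1-(2,4,6-trihydroxyphenyl)butan-1-one | CCCC(=O)c1c(O)cc(O)cc1O | intermediate
10 | 1-(2,6-dihydroxy-4-methoxyphenyl)butan-1-one | CCCC(=O)c1c(O)cc(OC)cc1O | intermediate
11 | acrylic acid | C=CC(=O)O | starting material
12 | 8-butanoyl-7-hydroxy-5-methoxy-3,4-dihydro-2H-chromen-2-one | CCCC(=O)c1c(O)cc(OC)c2CCC(=O)Oc12 | intermediate
13 | dilithium salt of 12 (7-phenoxide and C3 lactone enolate), not isolated | CCCC(=O)c1c([O-])cc(OC)c2CC=C([O-])Oc12.[Li+].[Li+] | intermediate
14 | 8-butanoyl-7-hydroxy-5-methoxy-3-[(2S)-2-methyl-2-(3-methylbut-2-en-1-yl)-3,5-dioxodecanoyl]-3,4-dihydro-2H-chromen-2-one (present as lithium salt, both C3 epimers), not isolated | CCCCCC(=O)CC(=O)[C@](C)(CC=C(C)C)C(=O)C1Cc2c(OC)cc(O)c(C(=O)CCC)c2OC1=O | intermediate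
15 | (4R)-6-[(3-butanoyl-2,4-dihydroxy-6-methoxyphenyl)methyl]-2-hexanoyl-3,5-dihydroxy-4-methyl-4-(3-methylbut-2-en-1-yl)cyclohexa-2,5-dien-1-one | CCCCCC(=O)C1=C(O)[C@](C)(CC=C(C)C)C(O)=C(Cc2c(OC)cc(O)c(C(=O)CCC)c2O)C1=O | target

Total step count: 7. Longest linear sequence: 4 steps (steps 1, 2, 3, 7 or steps 4, 5, 6, 7).

Steps most likely to fail

1. Step 7. The enolisation may take place at the butanoyl α-carbon instead of the lactone, the aryl-lactone enolate may self-condense or collapse to a ketene, the enolate may add to the vinylogous-ester carbons of 6 or merely deprotonate its pentyl α-CH2, or the cascade may stall at O-acylation. Fallback, setting out from 6 (with 10 as the second partner) and coming back at 15: 6 is opened with the lithium enolate of ethyl acetate (LiN(i-Pr)2, EtOAc, THF, −78 °C, two equivalents of enolate), a crossed Claisen with no competing ketone, to give ethyl (4S)-4-methyl-4-(3-methylbut-2-en-1-yl)-3,5,7-trioxododecanoate F1. F1 is cyclised with NaOEt in EtOH (Claisen cyclisation of a trioxoalkanoate) to (4R)-2-hexanoyl-3,5-dihydroxy-4-methyl-4-(3-methylbut-2-en-1-yl)cyclohexa-2,5-dien-1-one F2. The methylene bridge is then made in the classical way by condensing F2 with an excess of 10 and aqueous formaldehyde (KOH, water/EtOH, 0 °C → rt), which should give 15 after separation from the homo-coupled by-products.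

2. Step 3. The ligand may discriminate poorly between the faces of the flat pyranone anion, O-prenylation may persist, or the nucleophile may attack the substituted allyl terminus (reverse prenylation). Fallback, setting out from 4 and coming back at 6: 4 is prenylated without a chiral ligand (Pd(PPh3)4, 5, Et3N, THF, rt) to racemic 3-methyl-3-(3-methylbut-2-en-1-yl)-6-pentyl-2H-pyran-2,4(3H)-dione F3. The enantiomers are separated by preparative chromatography on an immobilised polysaccharide chiral stationary phase (hexane/EtOAc, no alcohol), the (S)-enantiomer being 6.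

3. Step 6. Hydroarylation of the acyl-deactivated ring may be sluggish, acrylic acid may polymerise, a second annulation may occur at the remaining phenol, or O-acylation and Fries-type reaction may lead to a chroman-4-one. Fallback, setting out from 10 and coming back at 12: 10 undergoes Pd(OAc)2-catalysed hydroarylation with ethyl propiolate in CF3CO2H/CH2Cl2 at rt (coumarin synthesis by alkyne hydroarylation and lactonisation) to give 8-butanoyl-7-hydroxy-5-methoxy-2H-chromen-2-one F4. The pyranone double bond of F4 is then hydrogenated (H2, Pd/C, EtOAc, rt) to 12.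

Further compounds
F1 | step 7 | ethyl (4S)-4-methyl-4-(3-methylbut-2-en-1-yl)-3,5,7-trioxododecanoate | CCCCCC(=O)CC(=O)[C@](C)(CC=C(C)C)C(=O)CC(=O)OCC
F2 | step 7 | (4R)-2-hexanoyl-3,5-dihydroxy-4-methyl-4-(3-methylbut-2-en-1-yl)cyclohexa-2,5-dien-1-one | CCCCCC(=O)C1=C(O)[C@](C)(CC=C(C)C)C(O)=CC1=O
F3 | step 3 | racemic 3-methyl-3-(3-methylbut-2-en-1-yl)-6-pentyl-2H-pyran-2,4(3H)-dione | CCCCCC1=CC(=O)C(C)(CC=C(C)C)C(=O)O1
F4 | step 6 | 8-butanoyl-7-hydroxy-5-methoxy-2H-chromen-2-one | CCCC(=O)c1c(O)cc(OC)c2ccc(=O)oc12
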